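Count the reagent.

| setting | summer | dusk | Thursday's | Sunday's |
|---|---|---|---|---|
| left-handed substrate | 1.5 M | 1.5 M | 1.5 M | 1.5 M |
| right-handed substrate | 1.5 M | 1.5 M | 1.5 M | 1.5 M |
| reagent | 1.65 M | 1.65 M | 1.65 M | 1.65 M |
| free catalyst | 10 mM | 22 mM | 15 mM | 15 mM |
| temperature | 5 °C | 18 °C | 25 °C | 10 °C |
| remark | run made earlier | run made earlier |  |  |
| time |  |  | 12 h | 12 h |

| run | time / h | left-handed product / % | right-handed product / % |
|---|---|---|---|
| summer | 10.0 | 30.1 | 2.0 |
| summer | 20.0 | 42.2 | 2.4 |
| summer | 25.0 | 42.8 | 2.1 |
| summer | 40.0 | 44.4 | 4.6 |
| dusk | 1.00 | 20.1 | 2.6 |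
| dusk | 2.50 | 34.7 | 1.8 |
| dusk | 6.00 | 45.5 | 1.1 |
| dusk | 15.0 | 46.9 | 2.4 |

(each reading ± 1 percentage point)

- free catalyst is single-handed; left-handed substrate and right-handed substrate are mirror images of each other, charged as a racemate, each of them at the stated concentration
- what may be going on: reagent + catalyst intermediate A -> free catalyst + left-handed product; free catalyst + left-handed substrate <-> catalyst intermediate A; reagent + catalyst intermediate B -> free catalyst + right-handed product; free catalyst -> spent catalyst; free catalyst + right-handed substrate <-> catalyst intermediate B

* which flask leads in share of left-handed product in all that became left-handed product or right-handed product ("all alike" within 1.5 percentage points) (Thursday's / Sunday's / all alike)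
* share of left-handed product in all that became left-handed product or right-handed product, Thursday's
* share of left-handed product in all that became left-handed product or right-handed product, Sunday's

Free catalyst binds left-handed substrate reversibly as catalyst intermediate A, and right-handed substrate as catalyst intermediate B. Reagent carries each intermediate on to its product and returns free catalyst, while free catalyst can also pass into spent catalyst. So each mole of either product costs one mole of reagent, and the reagent is the limiting reagent: its charge covers 55.0% of the two substrates together. Keep the ledger in that percent.

Enter the left-handed substrate first, which can claim 50.0%. What stays, 5.00%, is the reagent spare, the reagent charge less the left-handed substrate charge, over both substrates charged. Now close the books: a flask that turns its left-handed substrate wholly into product and uses its spare on right-handed product ends at a share of 90.9%.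

Next enter the readings. At 15.0 h, the dusk run shows 46.9% of left-handed product and 2.4% of right-handed product, which leaves 5.7 percentage points of reagent unentered, and its share reads 95.1%. The summer run's last reading gives 90.6%, but right-handed readings of 1.1% to 4.6% carry a scatter of 1 point, so these two shares are rough. My own reckoning takes the dusk reading for both new flasks, and holds it against the 90.9% of the closed books.

The forecast gives 94.8% for Thursday's and 94.8% for Sunday's, hence all alike, reasoning: “Thursday's catalyst dies sooner, while Sunday's turns over more slowly, so they end up similar.”

The flasks give 96.0% for Thursday's and 95.3% for Sunday's, so the answer is all alike, as forecast.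

    reagent + catalyst intermediate A → free catalyst + left-handed product (k = 0.710 L mol⁻¹ min⁻¹, Ea = 43.0 kJ mol⁻¹)
    free catalyst + left-handed substrate ⇌ catalyst intermediate A (K = 4.80 L mol⁻¹, k = 14.0 L mol⁻¹ min⁻¹, Ea = 40.0 kJ mol⁻¹, ΔH = −2.00 kJ mol⁻¹)
    reagent + catalyst intermediate B → free catalyst + right-handed product (k = 0.310 L mol⁻¹ min⁻¹, Ea = 69.0 kJ mol⁻¹)
    free catalyst → spent catalyst (k = 0.0130 min⁻¹, Ea = 93.0 kJ mol⁻¹)
    free catalyst + right-handed substrate ⇌ catalyst intermediate B (K = 0.170 L mol⁻¹, k = 100 L mol⁻¹ min⁻¹, Ea = 45.0 kJ mol⁻¹, ΔH = −37.0 kJ mol⁻¹)
    (constants at 25 °C)

Sunday's share rests mainly on the back reaction of catalyst intermediate B to free catalyst and right-handed substrate: with that back reaction taken away, the share is 4.72% against 95.3%. At 12.0 h, Sunday's holds 2.09% of right-handed product, less than its spare of 5.00%. A neighbour of Sunday's charged with 2.8 M of reagent has a spare of 43.3%, and its right-handed product reaches 6.63%, more than Sunday's spare. Its share of 88.3% stands 7.7 points below Thursday's, more than the margin of 1.5 points.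

The numbers in the tables were generated by integration for substances that don't exist.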